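**Plan**

1. Target numbering (furo[3,4-c]furan): C-1, O-2, C-3 (aryl), C-3a (OH), C-4, O-5, C-6 (aryl), C-6a (H). The SMILES defines the (3S,3aS,6R,6aR) isomer, in which both aryl groups lie on the concave (endo) face.
2. Retrosynthesis: cut C3a–C4 (Norrish–Yang photocyclisation; C-4 is the methyl of a 6-OCH3 ether, C-3a a ketone), then O2–C3 (carbenoid O–H insertion), then C3–C3a (Weinreb amide plus benzylic Grignard reagent), then C6–C6a (Evans syn-aldol).
3. Enabling feature: ring B (C3a–C4–O5–C6–C6a) is a 3-hydroxyoxolane in which C-4 is joined to C-6 only through O-5. In the C-3a ketone the carbonyl oxygen and the O–CH3 hydrogens are therefore 1,5-related (six-membered transition state), and no γ-hydrogen is within reach.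
4. Forward order: aldol (C6–C6a), O-methylation (puts the future C-4 on O-5), benzyl ketone (C3–C3a), diazo transfer and O–H insertion to close ring A (C1, O2, C3, C3a, C6a), photocyclisation to close ring B, desilylation.
5. Stereochemistry: C-6 and C-6a come from the (R)-4-benzyloxazolidinone-controlled syn-aldol. C-3 comes from ketonisation anti to the C-6a side chain (2,4-cis oxolanone). C-3a is relayed from C-6a by the cis-fusion forced on the biradical, which builds ring B on the face that carries both aryl groups.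

Key step: step 12

Remark: 3-[(tert-butyldimethylsilyl)oxy]propanoic acid is taken as a purchasable building block. Aryl silyl ethers are used so that the last step needs neither acid nor hydrogenolysis, both of which would endanger the endo-aryl benzylic ethers.

**Route**

Step 1
Reactants: 1 vanillin (4-hydroxy-3-methoxybenzaldehyde)
Product: 2 3-methoxy-4-[(triisopropylsilyl)oxy]benzaldehyde
Conditions: TIPSCl, imidazole, DMF, rt
Reagents that add atoms: chlorotriisopropylsilane (TIPSCl), CC(C)[Si](Cl)(C(C)C)C(C)C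
Why: Standard silylation of a phenol; the hindered aryl silyl ether should survive the organometallic, basic and photochemical steps and leave at the end with buffered fluoride.

Step 2
Reactants: 2 3-methoxy-4-[(triisopropylsilyl)oxy]benzaldehyde
Product: 3 {3-methoxy-4-[(triisopropylsilyl)oxy]phenyl}methanol
Conditions: NaBH4, EtOH/THF, 0 °C
Reagents that add atoms: none
Why: Chemoselective hydride reduction of the aldehyde to the benzylic alcohol.

Step 3
Reactants: 3 {3-methoxy-4-[(triisopropylsilyl)oxy]phenyl}methanol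
Product: 4 [4-(chloromethyl)-2-methoxyphenoxy]triisopropylsilane
Conditions: SOCl2, pyridine, CH2Cl2, 0 °C; used directly
Reagents that add atoms: thionyl chloride, O=S(Cl)Cl
Why: Chlorodehydroxylation of an electron-rich benzylic alcohol through its chlorosulfite, with pyridine taking up HCl so that the aryl silyl ether is kept.

Step 4
Reactants: 5 3-[(tert-butyldimethylsilyl)oxy]propanoic acid; 6 (R)-4-benzyl-1,3-oxazolidin-2-one
Product: 8 (4R)-4-benzyl-3-{3-[(tert-butyldimethylsilyl)oxy]propanoyl}-1,3-oxazolidin-2-one, via mixed pivalic anhydride 7 (not isolated)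
Conditions: PivCl, Et3N, THF, −20 °C; then 6, LiCl, −20 °C to rt
Reagents that add atoms: none
Why: N-acylation of the oxazolidinone through the mixed anhydride (LiCl-assisted), which avoids an acid chloride and its HCl in the presence of the silyl ether.

Step 5
Reactants: 8 (4R)-4-benzyl-3-{3-[(tert-butyldimethylsilyl)oxy]propanoyl}-1,3-oxazolidin-2-one; 2 3-methoxy-4-[(triisopropylsilyl)oxy]benzaldehyde
Product: 10 (4R)-4-benzyl-3-[(2R,3R)-2-{[(tert-butyldimethylsilyl)oxy]methyl}-3-hydroxy-3-{3-methoxy-4-[(triisopropylsilyl)oxy]phenyl}propanoyl]-1,3-oxazolidin-2-one, via dibutylboron Z-enolate 9 (not isolated)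
Conditions: Bu2BOTf, iPr2NEt, CH2Cl2, −78 to 0 °C; then 2, −78 to 0 °C; pH 7 buffer, MeOH, H2O2, 0 °C
Reagents that add atoms: none
Why: Evans syn-aldol reaction: the Z-boron enolate reacts through a Zimmerman–Traxler chair on the face away from the benzyl group of the (R)-auxiliary, which should set both new centres (the future C-6a and C-6) as 2R,3R.

Step 6
Reactants: 10 the syn-aldol imide
Product: 11 (2R,3R)-2-{[(tert-butyldimethylsilyl)oxy]methyl}-3-hydroxy-N-methoxy-3-{3-methoxy-4-[(triisopropylsilyl)oxy]phenyl}-N-methylpropanamide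
Conditions: MeNHOMe·HCl, AlMe3, CH2Cl2, −20 to 0 °C; aq. potassium sodium tartrate
Reagents that add atoms: N,O-dimethylhydroxylamine hydrochloride, CNOC.Cl
Why: Aluminium amide transamination of a β-hydroxy imide (assisted by the aluminium alkoxide of the free hydroxyl) should give the Weinreb amide and release the auxiliary without retro-aldol cleavage.

Step 7
Reactants: 11 the β-hydroxy Weinreb amide
Product: 12 (2R,3R)-2-{[(tert-butyldimethylsilyl)oxy]methyl}-N,3-dimethoxy-3-{3-methoxy-4-[(triisopropylsilyl)oxy]phenyl}-N-methylpropanamide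
Conditions: Me3OBF4, 1,8-bis(dimethylamino)naphthalene, 4 Å molecular sieves, CH2Cl2, 0 °C to rt
Reagents that add atoms: trimethyloxonium tetrafluoroborate, C[O+](C)C.F[B-](F)(F)F
Why: O-methylation with Meerwein salt and a non-nucleophilic base forms no alkoxide, so retro-aldol cleavage, silyl migration and epimerisation are avoided; this methyl carbon becomes C-4 of the target.

Step 8
Reactants: 12 the β-methoxy Weinreb amide; 4 [4-(chloromethyl)-2-methoxyphenoxy]triisopropylsilane
Product: 14 (3R,4R)-3-{[(tert-butyldimethylsilyl)oxy]methyl}-4-methoxy-1,4-bis{3-methoxy-4-[(triisopropylsilyl)oxy]phenyl}butan-2-one, via benzylic Grignard reagent 13 (not isolated)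
Conditions: Mg, Et2O, 0 °C (slow addition of 4); then 12, THF, −78 to 0 °C; aq. NH4Cl
Reagents that add atoms: none
Why: Weinreb ketone synthesis; the chelated tetrahedral intermediate stops at the ketone stage and keeps the α-centre (C-3) intact.

Step 9
Reactants: 14 the silyl-protected benzyl ketone
Product: 15 (3R,4R)-3-(hydroxymethyl)-4-methoxy-1,4-bis{3-methoxy-4-[(triisopropylsilyl)oxy]phenyl}butan-2-one
Conditions: HF·pyridine, pyridine, THF, 0 °C
Reagents that add atoms: none
Why: Buffered HF cleaves the primary alkyl silyl ether much faster than the aryl triisopropylsilyl ethers, and is done before the diazo group is present because HF would add to it.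

Step 10
Reactants: 15 the hydroxy benzyl ketone
Product: 16 (3R,4R)-1-diazo-3-(hydroxymethyl)-4-methoxy-1,4-bis{3-methoxy-4-[(triisopropylsilyl)oxy]phenyl}butan-2-one
Conditions: p-ABSA, DBU, MeCN, 0 °C
Reagents that add atoms: 4-acetamidobenzenesulfonyl azide (p-ABSA), CC(=O)Nc1ccc(cc1)S(=O)(=O)N=[N+]=[N-]
Why: Regitz diazo transfer to the benzylic methylene, by far the more acidic α-position, so the enolate toward C-3 (which could lose methanol) is not formed.

Step 11
Reactants: 16 the aryl diazo ketone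
Product: 18 (2S,4R)-4-[(R)-methoxy{3-methoxy-4-[(triisopropylsilyl)oxy]phenyl}methyl]-2-{3-methoxy-4-[(triisopropylsilyl)oxy]phenyl}oxolan-3-one, via enol 17 (not isolated)
Conditions: Rh2(OAc)4 (1 mol %), CH2Cl2, rt, slow addition of 16; then Et3N (0.1 equiv), rt
Reagents that add atoms: none
Why: Intramolecular O–H insertion of the rhodium carbenoid into the primary hydroxyl closes ring A as an oxolan-3-one; C-2 is set when enol 17 is protonated anti to the C-4 side chain and, being epimerisable, should converge on the 2,4-cis isomer, which is expected to be the more stable.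

Step 12
Reactants: 18 the 2,4-cis oxolan-3-one
Product: 20 (3S,3aS,6R,6aR)-3,6-bis{3-methoxy-4-[(triisopropylsilyl)oxy]phenyl}tetrahydro-1H,3H-furo[3,4-c]furan-3a(4H)-ol, via 1,5-biradical 19 (not isolated)
Conditions: hν (medium-pressure Hg lamp, Pyrex filter, λ > 290 nm), degassed benzene (0.005 M), 10–20 °C
Reagents that add atoms: none
Why: Norrish–Yang photocyclisation: n→π* excitation of the C-3 carbonyl of 18 is followed by 1,5-hydrogen transfer from the methoxy group through a six-membered transition state, giving 1,5-biradical 19 (ketyl carbon at the future C-3a, alkoxymethyl radical at the future C-4), which collapses by radical–radical combination. The closest known reaction type is the photocyclisation of β-alkoxy ketones to oxolan-3-ols by δ-hydrogen abstraction. The single ring closed, ring B (C3a–C4–O5–C6–C6a), forms by combination of the two ends of a 1,5-biradical, a five-membered closure that follows the hydrogen shift and has no polar trajectory to satisfy. The new stereocentre C-3a is controlled by C-6a: the C6a–C6–O5 tether can reach the planar ketyl carbon only on the ring face it already occupies, so the fusion is cis, the hydroxyl ends on the convex face, and the C-3 aryl group, cis to the tether in 18, ends endo like the C-6 aryl group fixed by the syn-aldol. The step needs δ-abstraction to be the only hydrogen transfer and to compete with α-cleavage: the γ atom is the ether oxygen, H-6 is β and the ring hydrogens cannot reach the carbonyl oxygen, so the three O–CH3 hydrogens are the only ones in range, while dilute, degassed benzene suppresses bimolecular photoreduction. Norrish type 1 cleavage of the C2–C3 bond is the competing channel and is dealt with under the risks.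

Step 13
Reactants: 20 the bis-silyl furofuranol
Product: 21 (3S,3aS,6R,6aR)-3,6-bis(4-hydroxy-3-methoxyphenyl)tetrahydro-1H,3H-furo[3,4-c]furan-3a(4H)-ol
Conditions: TBAF, AcOH, THF, 0 °C
Reagents that add atoms: none
Why: Buffered fluoride cleaves both aryl silyl ethers without acid or hydrogen, so the two endo-aryl benzylic ethers should neither epimerise nor be cleaved.

**Compound list**

1 | vanillin (4-hydroxy-3-methoxybenzaldehyde) | COc1cc(C=O)ccc1O | starting material
2 | 3-methoxy-4-[(triisopropylsilyl)oxy]benzaldehyde | COc1cc(C=O)ccc1O[Si](C(C)C)(C(C)C)C(C)C | intermediate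
3 | {3-methoxy-4-[(triisopropylsilyl)oxy]phenyl}methanol | COc1cc(CO)ccc1O[Si](C(C)C)(C(C)C)C(C)C | intermediate
4 | [4-(chloromethyl)-2-methoxyphenoxy]triisopropylsilane | COc1cc(CCl)ccc1O[Si](C(C)C)(C(C)C)C(C)C | intermediate
5 | 3-[(tert-butyldimethylsilyl)oxy]propanoic acid | CC(C)(C)[Si](C)(C)OCCC(=O)O | starting material
6 | (R)-4-benzyl-1,3-oxazolidin-2-one | O=C1N[C@H](Cc2ccccc2)CO1 | starting material
7 | 3-[(tert-butyldimethylsilyl)oxy]propanoic pivalic anhydride (not isolated) | CC(C)(C)[Si](C)(C)OCCC(=O)OC(=O)C(C)(C)C | intermediate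
8 | (4R)-4-benzyl-3-{3-[(tert-butyldimethylsilyl)oxy]propanoyl}-1,3-oxazolidin-2-one | CC(C)(C)[Si](C)(C)OCCC(=O)N1C(=O)OC[C@H]1Cc1ccccc1 | intermediate
9 | dibutylboron (Z)-enolate of 8 (not isolated) | CCCCB(CCCC)O/C(=C\CO[Si](C)(C)C(C)(C)C)N1C(=O)OC[C@H]1Cc1ccccc1 | intermediate
10 | (4R)-4-benzyl-3-[(2R,3R)-2-{[(tert-butyldimethylsilyl)oxy]methyl}-3-hydroxy-3-{3-methoxy-4-[(triisopropylsilyl)oxy]phenyl}propanoyl]-1,3-oxazolidin-2-one | CC(C)(C)[Si](C)(C)OC[C@@H](C(=O)N1C(=O)OC[C@H]1Cc1ccccc1)[C@@H](O)c1ccc(O[Si](C(C)C)(C(C)C)C(C)C)c(OC)c1 | intermediate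
11 | (2R,3R)-2-{[(tert-butyldimethylsilyl)oxy]methyl}-3-hydroxy-N-methoxy-3-{3-methoxy-4-[(triisopropylsilyl)oxy]phenyl}-N-methylpropanamide | CC(C)(C)[Si](C)(C)OC[C@@H](C(=O)N(C)OC)[C@@H](O)c1ccc(O[Si](C(C)C)(C(C)C)C(C)C)c(OC)c1 | intermediate
12 | (2R,3R)-2-{[(tert-butyldimethylsilyl)oxy]methyl}-N,3-dimethoxy-3-{3-methoxy-4-[(triisopropylsilyl)oxy]phenyl}-N-methylpropanamide | CC(C)(C)[Si](C)(C)OC[C@@H](C(=O)N(C)OC)[C@@H](OC)c1ccc(O[Si](C(C)C)(C(C)C)C(C)C)c(OC)c1 | intermediate
13 | {3-methoxy-4-[(triisopropylsilyl)oxy]benzyl}magnesium chloride (not isolated) | COc1cc(C[Mg]Cl)ccc1O[Si](C(C)C)(C(C)C)C(C)C | intermediate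
14 | (3R,4R)-3-{[(tert-butyldimethylsilyl)oxy]methyl}-4-methoxy-1,4-bis{3-methoxy-4-[(triisopropylsilyl)oxy]phenyl}butan-2-one | CC(C)(C)[Si](C)(C)OC[C@@H](C(=O)Cc1ccc(O[Si](C(C)C)(C(C)C)C(C)C)c(OC)c1)[C@@H](OC)c1ccc(O[Si](C(C)C)(C(C)C)C(C)C)c(OC)c1 | intermediate
15 | (3R,4R)-3-(hydroxymethyl)-4-methoxy-1,4-bis{3-methoxy-4-[(triisopropylsilyl)oxy]phenyl}butan-2-one | OC[C@@H](C(=O)Cc1ccc(O[Si](C(C)C)(C(C)C)C(C)C)c(OC)c1)[C@@H](OC)c1ccc(O[Si](C(C)C)(C(C)C)C(C)C)c(OC)c1 | intermediate
16 | (3R,4R)-1-diazo-3-(hydroxymethyl)-4-methoxy-1,4-bis{3-methoxy-4-[(triisopropylsilyl)oxy]phenyl}butan-2-one | OC[C@@H](C(=O)C(=[N+]=[N-])c1ccc(O[Si](C(C)C)(C(C)C)C(C)C)c(OC)c1)[C@@H](OC)c1ccc(O[Si](C(C)C)(C(C)C)C(C)C)c(OC)c1 | intermediate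
17 | (4R)-4-[(R)-methoxy{3-methoxy-4-[(triisopropylsilyl)oxy]phenyl}methyl]-2-{3-methoxy-4-[(triisopropylsilyl)oxy]phenyl}-4,5-dihydrofuran-3-ol (enol, not isolated) | COc1cc([C@H](OC)[C@H]2COC(c3ccc(O[Si](C(C)C)(C(C)C)C(C)C)c(OC)c3)=C2O)ccc1O[Si](C(C)C)(C(C)C)C(C)C | intermediate
18 | (2S,4R)-4-[(R)-methoxy{3-methoxy-4-[(triisopropylsilyl)oxy]phenyl}methyl]-2-{3-methoxy-4-[(triisopropylsilyl)oxy]phenyl}oxolan-3-one | COc1cc([C@H](OC)[C@H]2CO[C@@H](c3ccc(O[Si](C(C)C)(C(C)C)C(C)C)c(OC)c3)C2=O)ccc1O[Si](C(C)C)(C(C)C)C(C)C | intermediate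
19 | 1,5-biradical from 18: ketyl radical at C-3 of the oxolane, O–CH2 radical on the side-chain ether (not isolated) | COc1cc([C@H](O[CH2])[C@H]2CO[C@@H](c3ccc(O[Si](C(C)C)(C(C)C)C(C)C)c(OC)c3)[C]2O)ccc1O[Si](C(C)C)(C(C)C)C(C)C | intermediate
20 | (3S,3aS,6R,6aR)-3,6-bis{3-methoxy-4-[(triisopropylsilyl)oxy]phenyl}tetrahydro-1H,3H-furo[3,4-c]furan-3a(4H)-ol | COc1cc([C@@H]2OC[C@@]3(O)[C@@H]2CO[C@H]3c2ccc(O[Si](C(C)C)(C(C)C)C(C)C)c(OC)c2)ccc1O[Si](C(C)C)(C(C)C)C(C)C | intermediate
21 | (3S,3aS,6R,6aR)-3,6-bis(4-hydroxy-3-methoxyphenyl)tetrahydro-1H,3H-furo[3,4-c]furan-3a(4H)-ol | COc1cc([C@@H]2OC[C@@]3(O)[C@@H]2CO[C@H]3c2ccc(O)c(OC)c2)ccc1O | target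

**Step count**

Total: 13 steps. Longest linear sequence: 10 steps (steps 4–13, or step 1 followed by steps 5–13).

**Steps most likely to fail**

Step 12. The C-3 ketone of 18 is flanked by a benzylic, oxygen-substituted carbon, so Norrish type 1 cleavage of the C2–C3 bond can outrun the slower hydrogen transfer from a primary methoxy C–H. Reclosure of the acyl/benzylic biradical would scramble C-2 before ring B forms, and some material would be lost by decarbonylation. The fallback sets C-3 of the target after the photoreaction instead of before it. It sets out from 18: soft enolisation (TBSOTf, Et3N, CH2Cl2, 0 °C) should give the conjugated tert-butyldimethylsilyl enol ether F1. Rubottom oxidation (dimethyldioxirane, acetone/CH2Cl2, −78 °C) should give the 2-aryl-2-silyloxy oxolan-3-one F2, in which C-2 is no longer a controlling stereocentre and reversible α-cleavage is harmless. Irradiation as in step 12 should give the bicyclic silyl ketal F3. Ionic hydrogenation (Et3SiH, BF3·OEt2, CH2Cl2, −78 °C) then delivers hydride to the bicyclic oxocarbenium ion from the convex face, which places the aryl group endo and comes back to the route at 20.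

Step 11. The carbenoid may be diverted to an oxonium ylide at the methoxy oxygen or to attack on an arene, and protonation of the enol may show poor facial selectivity at C-2. The fallback closes ring A by substitution instead of insertion. It sets out from 15: bromination of the benzylic methylene (PhNMe3Br3, THF, 0 °C) should give the α-bromo ketone F4. A 5-exo-tet Williamson closure by the primary hydroxyl (K2CO3, acetone, rt), followed by the Et3N equilibration of step 11, comes back to the route at 18.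

Step 8. Wurtz-type homocoupling during formation of the electron-rich benzylic Grignard reagent, and deprotonation of the Weinreb amide at C-2 with loss of methanol, may erode the ketone synthesis. The fallback uses a sulfone-stabilised benzylic anion. It sets out from 4 and 12: displacement of chloride in 4 (PhSO2Na, DMF, rt) should give the benzylic phenyl sulfone F5. Its lithium derivative (n-BuLi, THF, −78 °C, 2 equiv) should acylate with 12 to give the β-keto sulfone F6. Reductive desulfonylation (SmI2, THF/MeOH, −78 °C) comes back to the route at 14.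

Further compounds

F1 | step 12 | tert-butyldimethylsilyl enol ether of 18 (C2=C3 enol ether; 4R, side chain R) | COc1cc([C@H](OC)[C@H]2COC(c3ccc(O[Si](C(C)C)(C(C)C)C(C)C)c(OC)c3)=C2O[Si](C)(C)C(C)(C)C)ccc1O[Si](C(C)C)(C(C)C)C(C)C
F2 | step 12 | (4R)-2-[(tert-butyldimethylsilyl)oxy]-4-[(R)-methoxy{3-methoxy-4-[(triisopropylsilyl)oxy]phenyl}methyl]-2-{3-methoxy-4-[(triisopropylsilyl)oxy]phenyl}oxolan-3-one (either configuration at C-2) | COc1cc([C@H](OC)[C@H]2COC(O[Si](C)(C)C(C)(C)C)(c3ccc(O[Si](C(C)C)(C(C)C)C(C)C)c(OC)c3)C2=O)ccc1O[Si](C(C)C)(C(C)C)C(C)C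
F3 | step 12 | (3aS,6R,6aR)-3-[(tert-butyldimethylsilyl)oxy]-3,6-bis{3-methoxy-4-[(triisopropylsilyl)oxy]phenyl}tetrahydro-1H,3H-furo[3,4-c]furan-3a(4H)-ol (either configuration at C-3) | COc1cc([C@@H]2OC[C@@]3(O)[C@@H]2COC3(O[Si](C)(C)C(C)(C)C)c2ccc(O[Si](C(C)C)(C(C)C)C(C)C)c(OC)c2)ccc1O[Si](C(C)C)(C(C)C)C(C)C
F4 | step 11 | (3R,4R)-1-bromo-3-(hydroxymethyl)-4-methoxy-1,4-bis{3-methoxy-4-[(triisopropylsilyl)oxy]phenyl}butan-2-one (either configuration at C-1) | OC[C@@H](C(=O)C(Br)c1ccc(O[Si](C(C)C)(C(C)C)C(C)C)c(OC)c1)[C@@H](OC)c1ccc(O[Si](C(C)C)(C(C)C)C(C)C)c(OC)c1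
F5 | step 8 | {4-[(benzenesulfonyl)methyl]-2-methoxyphenoxy}triisopropylsilane | COc1cc(CS(=O)(=O)c2ccccc2)ccc1O[Si](C(C)C)(C(C)C)C(C)C
F6 | step 8 | (3R,4R)-1-(benzenesulfonyl)-3-{[(tert-butyldimethylsilyl)oxy]methyl}-4-methoxy-1,4-bis{3-methoxy-4-[(triisopropylsilyl)oxy]phenyl}butan-2-one (either configuration at C-1) | CC(C)(C)[Si](C)(C)OC[C@@H](C(=O)C(c1ccc(O[Si](C(C)C)(C(C)C)C(C)C)c(OC)c1)S(=O)(=O)c1ccccc1)[C@@H](OC)c1ccc(O[Si](C(C)C)(C(C)C)C(C)C)c(OC)c1
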